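The numbers in the tables come from a simulation for an exercise.

In a one-step world, L comes from E meeting D once, G merely multiplies, and the rate follows c(E)·c(D)·c(G). Two chemists argue over red and amber, and the first keeps that world.

all flasks: temperature 5 °C

|  | E | D | G | remark | time |
|---|---|---|---|---|---|
| Sunday's | 0.32 M | 0.105 M | 0.80 mM | run made earlier |  |
| Monday's | 0.10 M | 0.105 M | 0.80 mM | run made earlier |  |
| red | 0.21 M | 0.300 M | 0.50 mM |  | 15 min |
| amber | 0.21 M | 0.105 M | 0.80 mM |  | 15 min |

| run | time / min | L / % |
|---|---|---|
| Sunday's | 1.50 | 1.8 |
| Sunday's | 3.00 | 5.7 |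
| Sunday's | 5.00 | 9.6 |
| Sunday's | 6.00 | 10.7 |
| Sunday's | 8.00 | 16.0 |
| Sunday's | 10.0 | 18.8 |
| Monday's | 0.667 | 1.9 |
| Monday's | 1.33 | 4.8 |
| Monday's | 2.00 | 6.8 |
| Monday's | 3.00 | 8.1 |
| Monday's | 5.00 | 17.1 |
| Monday's | 10.0 | 29.5 |

(readings scatter by 1 percentage point)

- which one finishes higher in amount of L, in percent of the E charged ("neither" within 2 percentage points) (red / amber / neither)
- amount of L at the end, in percent of the E charged, red
- amount of L at the end, in percent of the E charged, amber

- the earlier runs were read with a standard deviation of 1 percentage point
- no earlier run changes the charge of G; that part of a forecast is a guess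

Both take one D per L. Amber's D then pays for 50.0% of its E. This is the D ceiling, the charge of D over the charge of E. With less D than E, D is amber's limiting reagent. Red's ratio of D to E is 143%, so in red D outlasts E and the ratio is no ceiling on L. The share of D left is that ratio minus L, over the ratio.

The first chemist starts from the one-step rate: red begins at 1.79 times amber's rate, and amber's D drains faster, so red wins.

The second chemist points to Sunday's run. Its ceiling is 32.8%. L read 9.6% at 5.00 min and 18.8% at 10.0 min, close to a straight line, yet the D left had reached 42.7%. To this chemist c(D) hardly counts. If G multiplies, which no run tests, red begins at 0.625 of amber's rate, and amber wins.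

My own reckoning lies between them: the comparison drifts. When L reaches half of amber's ceiling, 25.0%, amber holds half its D, while red, at the same L, holds 82.5% of its D. I expect amber to lead early and red to close the gap.

The second chemist's number is the forecast: red 22% (15% to 31%), amber 32% (27% to 37%), and “Amber should finish higher.”

The flask gives red 31.1% and amber 30.6%, a gap of less than 2 percentage points, so the answer is neither.

    E + Q ⇌ J (K = 1.30 /M, k = 200 /M/min, Ea = 52.0 kJ/mol, ΔH = −8.00 kJ/mol)
    J → Z (k = 150 /min, Ea = 75.0 kJ/mol)
    D + G ⇌ Q (K = 15.0 /M, k = 400 /M/min, Ea = 38.0 kJ/mol, ΔH = −15.0 kJ/mol)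
    Z → G + L (k = 38.0 /min, Ea = 74.0 kJ/mol)
    (constants at 5 °C)

The second view is right at 7.50 min: amber's L stood at 18.0%, higher than red's 16.6%. In amber at the end, D + G and Q relax by their own step with a half-life of 0.967 s, far shorter than the 17 min forward half-life of E by the step E + Q alone. Amber's Q fell from 31.3% to 24.9% of the catalyst charged between half time and the end, while red's went from 50.4% to 52.4%. Amber ended at 61.2% of its ceiling, with 38.4% of its D left unbound. Left until 1.0 h, amber reached 49.5%, close to its ceiling, with 0.92% of its D left unbound.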